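The numbers in the tables were computed for substances that don't exist, noise included.

Late readings are what to watch, so we start there. In Friday's run D reads 2.0% at 10.0 min. In Sunday's run, with more D charged, it reads 2.9% at 5.00 min and 3.0% at 10.0 min, so D stands still without reaching zero. But Q drops from 20.2% on Friday to 15.2% on Sunday, so the end depends on the charge. That suggests a ligand released at each exchange and pushing back, with concentration [J]+2[Q].

So we watch the balance number, a reaction quotient: [J]/[D] times that concentration. Friday's last readings give 46.4 mM, and Sunday's give 45.5 mM. With a scatter of 0.3 percentage points on so small a D, these two readings do not differ.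

| setting | Friday's | Sunday's | flask |
|---|---|---|---|
| D | 1 mM | 1.5 mM | 2.0 mM |
| L | 0.66 mM (held) | 0.66 mM (held) | 0.66 mM (held) |
| remark | run made earlier | run made earlier |  |
| time |  |  | 8.0 min |

| run | time / min | D / % | Q / % | J / % |
|---|---|---|---|---|
| Friday's | 0.833 | 39.7 | 15.1 | 45.2 |
| Friday's | 2.00 | 9.0 | 19.0 | 70.8 |
| Friday's | 4.00 | 2.9 | 20.3 | 77.5 |
| Friday's | 10.0 | 2.0 | 20.2 | 78.2 |
| Sunday's | 2.50 | 7.0 | 14.4 | 78.6 |
| Sunday's | 5.00 | 2.9 | 14.9 | 82.3 |
| Sunday's | 8.00 | 2.9 | 14.9 | 81.4 |
| Sunday's | 10.0 | 3.0 | 15.2 | 81.4 |

(standard deviation of a reading: 0.3 percentage points)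

- why nothing more happens at 8.0 min, or that something still does (it is still moving / all of D has reacted / forward and back rates have come level)
- share of the D used up at 8.0 min
- Q at 8.0 min, in percent of the D charged
- J at 8.0 min, in percent of the D charged

- at the start none of L is in solution
- the reaction counts as stopped when no species that holds the D changes by six tenths of a point or more over the second half of the time

For the new flask we reckon roughly, keeping Sunday's shares of J and Q. Friday's number then leaves 3.92% of D. The forecast says forward and back rates have come level, with 96.1% of D used up (95.5% to 96.7%), Q 12% and J 84.1%, on the ground that “these are true equilibria, not exhaustion of D”.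

In the flask at 8.0 min, the outcome is that forward and back rates have come level, with 95.8% of D used up, Q 11.8% and J 83.9%.

    D + G ⇌ Z + J (K = 80.0, k = 45.0 M⁻¹ s⁻¹)
    J + G ⇌ Z + Q (K = 0.570, k = 76.0 M⁻¹ s⁻¹)
    2 G → X (k = 34.0 M⁻¹ s⁻¹)
    L ⇌ G, rate k4*(csat - [G]) (kL = 0.150 s⁻¹)

The released ligand is Z. At 8.00 min the forward step from D and G has, by its forward rate alone, a half-life of 0.48 min, short against the 8.0 min of this flask, yet D stands at 4.25% then and at 4.24% at 80.0 min. The balance number of this flask at 8.0 min is 42.5 mM. A neighbouring flask with the same charge, read at 2.0 min, has D at 12%, and its balance number of 12.4 mM is lower than this flask's and than Friday's reading.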